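## The problem

Target **27** is built on a single, monocyclic cyclopentane, so no ring fusion helps with stereocontrol. With the ring numbered C1 (CH2O‑acyl), C2 (CH3), C3 (O‑acyl), C4 (CH2) and C5 (CH(CH2OH)2), the four ring stereocentres are (1S,2R,3R,5R). Every neighbouring pair is trans: the oxygenated groups at C1 and C3 lie on one face, the methyl group and the three‑carbon branch on the other. A C3 oxygen can steer a reagent to a C1=C2 double bond, and C1, flanked by C2 and C5, can be corrected by epimerisation while it carries a carbonyl group. The branch carbon is not stereogenic. The two identical (3S,4E)‑4‑formyl‑3‑(2‑oxoethyl)hex‑4‑enoyl chains each carry a stereocentre and a trisubstituted E enal that the ring cannot influence, so they must be made enantiopure on their own. The finished molecule holds four aldehydes (two enals and two enolisable CH2CHO groups, paired as 1,5‑dialdehydes), two esters and a free 1,3‑diol. Acid would acetalise aldehydes with the diol, and base would bring aldol chemistry and acyl migration, so the aldehydes must appear last, under neutral conditions, with the diol already free. The feature that opens the route is the array CH2O–C1–C2(CH3)–C3(O) together with the C5 branch. It is the carvone skeleton with the carbonyl carbon pushed out of the ring: C2–C5 and the branch correspond to C2–C5 and the isopropenyl group of (R)‑carvone, C1 to carvone C6, the exocyclic CH2O carbon to the carbonyl carbon, and the C3 oxygen to the oxygen of carvone 2,3‑epoxide.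

## Retrosynthesis

**27 ⇒ 26.** In each arm the formyl carbon of the enal and the carbonyl carbon of the oxoethyl group are reconnected, which gives a cyclopentane cis‑1,2‑diol (retro‑Malaprade). The alternative, oxidising four primary alcohols while the branch diol is still protected, would leave a deprotection to be done in the presence of four aldehydes. Hexaol **26** has no aldehyde at all. The forward step only asks periodate to cleave the two vicinal diols and to leave the 1,3‑diol and the esters alone.

**26 ⇒ 25 ⇒ 15 + two 24.** The three acetonides are put back and the two ester C–O bonds are cut. Because both arms are the same acid **24**, one acylation serves both hydroxyls of core diol **15**, and one aqueous acid treatment removes all three acetals before any aldehyde exists. The forward reactions must acylate the hindered secondary C3 hydroxyl and hydrolyse the acetals without acyl migration.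

**24 ⇒ 23 ⇒ 20 ⇒ 17 ⇒ 16.** The exocyclic C=C bond is cut (Wittig), then the bond between the ring and the CH2CO2Me group (enolate alkylation). This leads to the D‑ribose‑derived cyclopentenone acetonide **16**. A conjugate addition to **16** would place the chain on the β‑carbon and give the wrong connectivity after diol cleavage, so the chain has to enter at the α‑carbon of saturated ketone **17**. The acetonide masks both future formyl carbons and directs the alkylation to the opposite face. The forward steps must give the trans alkylation product, the E ethylidene and no epimerisation next to the ketone.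

**15 ⇒ 14 ⇒ 13 ⇒ 12.** The primary alcohol goes back to the methyl ester, C1 is inverted, and the two C–H bonds at C1 and C2 are removed to give enoate **12**. Hydrogen has to enter C2 on the face of the C3 hydroxyl, which a hydroxyl‑directed hydrogenation does; a conjugate reduction would have no such guide. The cis,cis ester **13** that results is then the less stable C1 epimer and can be equilibrated to **14**.

**12 ⇒ 11 ⇒ 9 ⇒ 8.** The two C–O bonds of the branch are cut: the acetonide, then a retro‑hydroboration and a retro‑allylic oxidation back to the isopropenyl group of **8**. Both oxygens come from reagents, no stereocentre arises, and the terpene side chain is used as it stands.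

**8 ⇒ 4 (key disconnection).** The C1–C2 ring bond of **8** is cut and C2 is re‑attached to the exocyclic carbon as a ketone, while the C3 hydroxyl and the C1=C2 double bond fold back into an epoxide. This gives the six‑membered diazo epoxy ketone **4**. A Favorskii contraction of the corresponding chlorohydrin would form the same bond, but it gives a saturated ester with the C2 methyl fixed in the rearrangement itself. The Wolff route delivers the enoate and the free C3 hydroxyl in one operation and leaves C2 to the directed hydrogenation. The forward step needs rearrangement to beat other carbene pathways.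

**4 ⇒ 2 ⇒ 1.** The diazo group is removed (diazo transfer at the only enolisable α‑carbon) and the epoxide is taken back to the enone of (R)‑carvone **1**. Nucleophilic epoxidation anti to the isopropenyl group fixes the C3 configuration relative to C5.

## Roads not taken

**Alternative 1:** Both arms would be attached as achiral, symmetric units to give tetra‑aldehyde **A1**. A chiral secondary amine would then form the enamine of one of the two diastereotopic CH2CHO branches in each arm and condense it with acetaldehyde, giving the silylene‑protected target **A2**. This creates both C4'=C5' bonds and both C3' centres in one late step, and the E enal is the thermodynamic product of a condensation. In arm economy this road is better than the chosen one: no chiral arm has to be made, which would save steps 10–13. Its weak points are serious for this target. An amine‑catalysed cross‑condensation with acetaldehyde as acceptor competes with acetaldehyde self‑condensation. Four aldehydes are exposed to an amine. Each of two remote prochiral centres must be differentiated by the catalyst alone, so any error gives inseparable diastereomers. The silylene must finally come off in the presence of the aldehydes. The chosen plan sets against this a fixed source of arm configuration (enone **16**) and an end‑game in which the aldehydes never meet an amine, base or acid.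

**Alternative 2:** The ring would be closed from the acyclic diazoketone **A3**. A copper carbenoid (for example with Cu(acac)2) at C4 adds to the C5=C(branch) double bond and gives the bicyclic spiro‑cyclopropyl ketone **A4**. Reductive opening of the cyclopropyl ketone would then release the C5 branch with both oxygens already in place. This is a real advantage over the chosen plan, which needs an allylic oxidation and a hydroboration (steps 4 and 5) to build the 1,3‑diol, and it avoids photochemistry. Against it, **A3** already contains the C1 and C2 centres and needs its own asymmetric synthesis of several steps. C5 is set only by the facial preference of the cyclopropanation relative to C1. The C3 ketone must afterwards be reduced to the alcohol trans to the C2 methyl, next to an epimerisable centre. The chosen plan takes C3 and C5 from a terpene without any asymmetric step and reaches the functionalised ring in three steps.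

**Alternative 3:** A vinyl copper reagent would add to C1 of enone **A5**, and the enolate would be methylated at C2 in the same pot to give the all‑trans ketone **A6**. The vinyl group is a latent CH2OH. This is the most convergent way to set C1 and C2, both trans to their neighbours in one operation, and in this respect it is better than the hydrogenation–epimerisation pair of the chosen plan (steps 7 and 8). Its weak points are the supply of enantiopure **A5**, which has no cheap chiral‑pool source; proton transfer and over‑alkylation when cyclopentanone enolates from cuprate additions are methylated; and the reduction of the C3 ketone, where hydride prefers the face away from the C2 methyl and gives the wrong C3 alcohol, so that an inversion would be needed. The chosen plan has C3 correct from the epoxide and needs no step at that centre.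

Key step: step 3

## Route

Assumption: enone **16**, the cyclopentenone acetonide derived from D‑ribose, is taken as a purchased building block; its two ring oxygens end as the formyl oxygens of each arm.

Step 1
Reactants: 1 (R)‑(−)‑carvone
Product: 2 (1R,4R,6R)‑1‑methyl‑4‑(prop‑1‑en‑2‑yl)‑7‑oxabicyclo[4.1.0]heptan‑2‑one (epoxide trans to isopropenyl)
Conditions: 30% aq. H2O2, NaOH (cat.), MeOH, 0 °C
Reagents that add atoms: hydrogen peroxide, OO
Why: Weitz–Scheffer epoxidation; hydroperoxide adds to the enone β‑carbon anti to the isopropenyl group, which sets the C3 oxygen trans to the C5 branch, and the isolated 1,1‑disubstituted alkene is inert to the nucleophilic oxidant.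

Step 2
Reactants: 2 epoxy ketone
Product: 4 (1R,4S,6R)‑3‑diazo‑1‑methyl‑4‑(prop‑1‑en‑2‑yl)‑7‑oxabicyclo[4.1.0]heptan‑2‑one, via trifluoroacetyl diketone 3 (not isolated)
Conditions: LiN(SiMe3)2, THF, −78 °C; CF3CO2CH2CF3, −78 °C; 5% aq. HCl; then MsN3, Et3N, H2O (1 equiv), MeCN, 20 °C
Reagents that add atoms: methanesulfonyl azide, CS(=O)(=O)N=[N+]=[N-]; 2,2,2‑trifluoroethyl trifluoroacetate, O=C(OCC(F)(F)F)C(F)(F)F (its trifluoroacetyl group is carried only by 3)
Why: Only the CH2 next to the carbonyl can be deprotonated, since the other α‑carbon is the fully substituted epoxide carbon; Claisen‑type trifluoroacetylation activates it, and Regitz‑type detrifluoroacetylative diazo transfer gives the diazoketone under conditions mild enough for the epoxide.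

Step 3
Reactants: 4 diazo epoxy ketone; 5 methanol
Product: 8 methyl (3R,5S)‑3‑hydroxy‑2‑methyl‑5‑(prop‑1‑en‑2‑yl)cyclopent‑1‑ene‑1‑carboxylate (hydroxyl trans to isopropenyl), via ketene 6 (not isolated), via ester enol 7 (not isolated)
Conditions: hν (365 nm), MeOH, 0 °C
Reagents that add atoms: methanol (5), CO
Why: Photochemical Wolff rearrangement: excitation of the s‑Z‑locked cyclic diazoketone expels N2 and, in concert, shifts the methyl‑bearing epoxide carbon (C2 of the target ring), the only carbon able to migrate, from the carbonyl carbon to the diazo carbon with retention. This 1,2‑shift, not a cyclisation, is the mode of ring formation: the six‑membered ring contracts to the cyclopentane and the former carbonyl carbon is pushed out as the ketene carbon of 6. Methanol adds to the ketene to give ester enol 7, whose enol double bond is aligned with the adjacent epoxide C–O bond, so a vinylogous β‑elimination opens the epoxide, forms the C1=C2 enoate and leaves the oxygen on C3. The closest known reaction types are the photolysis of α,β‑epoxy diazomethyl ketones in alcohols to γ‑hydroxy‑α,β‑unsaturated esters and the Wolff ring contraction of cyclic 2‑diazo ketones; here both operate in one substrate. No stereocentre is created: C3 keeps its epoxide C–O bond and C5 is untouched, so both come from 2. The step needs rearrangement to win over carbene O–H insertion and 1,2‑hydride shift; the enforced s‑Z geometry, which favours the concerted path, and direct irradiation without a metal catalyst secure this. It also needs the enol to eliminate faster than it ketonises, which the strained, well‑aligned epoxide bond should ensure; a trace of Et3N before work‑up would complete the opening if needed.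

Step 4
Reactants: 8 hydroxy enoate
Product: 9 methyl (3R,5S)‑3‑hydroxy‑5‑(3‑hydroxyprop‑1‑en‑2‑yl)‑2‑methylcyclopent‑1‑ene‑1‑carboxylate
Conditions: SeO2 (cat.), t‑BuOOH, CH2Cl2, 20 °C
Reagents that add atoms: tert‑butyl hydroperoxide, CC(C)(C)OO; selenium dioxide, O=[Se]=O
Why: Riley allylic oxidation (ene reaction, then [2,3]‑sigmatropic shift); the electron‑rich 1,1‑disubstituted alkene reacts in preference to the electron‑poor tetrasubstituted enoate, and the methyl group is oxidised in preference to the ring methine.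

Step 5
Reactants: 9 allylic alcohol
Product: 11 methyl (3R,5S)‑5‑(1,3‑dihydroxypropan‑2‑yl)‑3‑hydroxy‑2‑methylcyclopent‑1‑ene‑1‑carboxylate, via tris‑borane adduct 10 (not isolated)
Conditions: 9‑BBN‑H (3.5 equiv), THF, 0 to 20 °C; then NaBO3·4H2O, H2O, 20 °C
Reagents that add atoms: sodium perborate, [Na+].[Na+].O[B-]1(O)OO[B-](O)(O)OO1 (oxygen of the new hydroxyl); 9‑borabicyclo[3.3.1]nonane, B1C2CCCC1CCC2 (boron only in 10)
Why: Anti‑Markovnikov hydroboration–oxidation; the hindered borane adds boron to the terminal carbon of the 1,1‑disubstituted alkene and leaves the tetrasubstituted enoate and the ester untouched, perborate oxidises the C–B bond without hydrolysing the ester, and the new branch carbon bears two identical CH2OH groups, so no stereocentre results.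

Step 6
Reactants: 11 triol
Product: 12 methyl (3R,5S)‑5‑(2,2‑dimethyl‑1,3‑dioxan‑5‑yl)‑3‑hydroxy‑2‑methylcyclopent‑1‑ene‑1‑carboxylate
Conditions: Me2C(OMe)2, PPTS (cat.), acetone, 20 °C
Reagents that add atoms: 2,2‑dimethoxypropane, COC(C)(C)OC
Why: Acid‑catalysed transacetalisation; only the 1,3‑diol can close a six‑membered cyclic acetal, so the C3 hydroxyl stays free for the next step.

Step 7
Reactants: 12 acetonide enoate
Product: 13 methyl (1R,2R,3R,5S)‑5‑(2,2‑dimethyl‑1,3‑dioxan‑5‑yl)‑3‑hydroxy‑2‑methylcyclopentane‑1‑carboxylate (ester, methyl and dioxanyl cis; hydroxyl on the other face)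
Conditions: [Ir(cod)(PCy3)(py)]PF6 (10 mol%), H2 (1–10 bar), CH2Cl2, 20 °C
Reagents that add atoms: none
Why: Hydroxyl‑directed homogeneous hydrogenation; the allylic C3 hydroxyl binds the cationic iridium and both hydrogens are delivered to its face, which is also the face opposite the C5 substituent, so C2 gets its methyl trans to the oxygen and C1 its ester cis to the methyl.

Step 8
Reactants: 13 cis,cis ester
Product: 14 methyl (1S,2R,3R,5S)‑5‑(2,2‑dimethyl‑1,3‑dioxan‑5‑yl)‑3‑hydroxy‑2‑methylcyclopentane‑1‑carboxylate (all neighbouring substituents trans)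
Conditions: NaOMe (0.2 equiv), MeOH, 50 °C
Reagents that add atoms: none
Why: Thermodynamic epimerisation through the ester enolate; the ester moves from the face it shares with both neighbours to the opposite face, and if the now cis C3 hydroxyl lactonises, step 9 reduces ester and lactone to the same diol.

Step 9
Reactants: 14 all‑trans ester
Product: 15 (1R,2R,3S,4R)‑4‑(2,2‑dimethyl‑1,3‑dioxan‑5‑yl)‑3‑(hydroxymethyl)‑2‑methylcyclopentan‑1‑ol
Conditions: LiAlH4, THF, 0 °C
Reagents that add atoms: none
Why: Hydride reduction of the ester to the primary alcohol; from here C1 is no longer epimerisable and the acetonide is inert.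

Step 10
Reactants: 16 (3aR,6aR)‑2,2‑dimethyl‑3a,6a‑dihydro‑4H‑cyclopenta[d][1,3]dioxol‑4‑one
Product: 17 (3aR,6aR)‑2,2‑dimethyltetrahydro‑4H‑cyclopenta[d][1,3]dioxol‑4‑one
Conditions: H2 (1 bar), 10% Pd/C, EtOAc, 20 °C
Reagents that add atoms: none
Why: Heterogeneous hydrogenation of the enone C=C bond; no stereocentre is formed or touched.

Step 11
Reactants: 17 saturated ketone; 18 methyl bromoacetate
Product: 20 methyl 2‑[(3aR,5S,6aR)‑2,2‑dimethyl‑4‑oxotetrahydro‑4H‑cyclopenta[d][1,3]dioxol‑5‑yl]acetate (side chain trans to the acetonide), via lithium enolate 19 (not isolated)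
Conditions: LiN(i‑Pr)2, THF, −78 °C; BrCH2CO2Me, DMPU, −78 to −30 °C
Reagents that add atoms: methyl bromoacetate (18), COC(=O)CBr
Why: Kinetic enolate alkylation; the amide base removes a proton from the unhindered CH2 and not from the ring‑fusion CH, and the electrophile enters on the convex face of the cis‑fused bicycle, trans to the acetonide, which fixes the future (S) centre of the arm.

Step 12
Reactants: 20 keto ester; 21 ethyltriphenylphosphonium bromide
Product: 23 methyl 2‑[(3aS,4E,5S,6aR)‑4‑ethylidene‑2,2‑dimethyltetrahydro‑4H‑cyclopenta[d][1,3]dioxol‑5‑yl]acetate (vinyl methyl on the side of the ring carbon bearing the side chain), via phosphorus ylide 22 (not isolated)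
Conditions: KOt‑Bu, THF, 0 °C; then 20, −20 to 20 °C
Reagents that add atoms: ethyltriphenylphosphonium bromide (21), CC[P+](c1ccccc1)(c1ccccc1)c1ccccc1.[Br-]
Why: Wittig olefination with a non‑stabilised ylide; under kinetic control such ylides place their alkyl group beside the bulkier α‑carbon of an α‑branched cyclopentanone (as in the ethylidenation of 17‑oxo steroids), here the carbon with the side chain and not the one whose oxygen is tied back in the dioxolane, which gives the E alkene; the minor isomer is removed by chromatography, and the low temperature keeps the α‑centre from epimerising.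

Step 13
Reactants: 23 ethylidene ester
Product: 24 2‑[(3aS,4E,5S,6aR)‑4‑ethylidene‑2,2‑dimethyltetrahydro‑4H‑cyclopenta[d][1,3]dioxol‑5‑yl]acetic acid
Conditions: LiOH, THF/H2O, 0 to 20 °C; then 1 M HCl to pH 3
Reagents that add atoms: lithium hydroxide, [Li+].[OH-]
Why: Saponification of the methyl ester; the stereocentre is no longer next to a carbonyl group and the acetonide survives the brief acidification.

Step 14
Reactants: 15 core diol; 24 arm acid (2.4 equiv)
Product: 25 [(1S,2R,3R,5R)‑5‑(2,2‑dimethyl‑1,3‑dioxan‑5‑yl)‑3‑({[(3aS,4E,5S,6aR)‑4‑ethylidene‑2,2‑dimethyltetrahydro‑4H‑cyclopenta[d][1,3]dioxol‑5‑yl]acetyl}oxy)‑2‑methylcyclopentyl]methyl [(3aS,4E,5S,6aR)‑4‑ethylidene‑2,2‑dimethyltetrahydro‑4H‑cyclopenta[d][1,3]dioxol‑5‑yl]acetate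
Conditions: DCC, DMAP (cat.), CH2Cl2, 0 to 20 °C
Reagents that add atoms: none
Why: Steglich esterification; the acyl‑pyridinium intermediate acylates the primary and the hindered secondary hydroxyl alike, and the acid has no α‑stereocentre to lose.

Step 15
Reactants: 25 tris‑acetonide bis‑ester
Product: 26 [(1S,2R,3R,5R)‑5‑(1,3‑dihydroxypropan‑2‑yl)‑3‑({[(1S,2E,3S,4R)‑2‑ethylidene‑3,4‑dihydroxycyclopentyl]acetyl}oxy)‑2‑methylcyclopentyl]methyl [(1S,2E,3S,4R)‑2‑ethylidene‑3,4‑dihydroxycyclopentyl]acetate
Conditions: 1 M aq. HCl, THF, 20 °C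
Reagents that add atoms: none
Why: Acid‑catalysed acetal hydrolysis of all three acetonides while no aldehyde is present; the arm hydroxyls are trans to the ester side chain and cannot lactonise, and the branch diol is too far from either ester for acyl migration.

Step 16
Reactants: 26 hexaol
Product: 27 [(1S,2R,3R,5R)‑5‑(1,3‑dihydroxypropan‑2‑yl)‑3‑{[(3S,4E)‑4‑formyl‑3‑(2‑oxoethyl)hex‑4‑enoyl]oxy}‑2‑methylcyclopentyl]methyl (3S,4E)‑4‑formyl‑3‑(2‑oxoethyl)hex‑4‑enoate (CNP0313563.1)
Conditions: NaIO4 (2.4 equiv), THF/H2O, pH 7 buffer, 0 °C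
Reagents that add atoms: none
Why: Malaprade glycol cleavage; periodate cleaves only the two cyclic cis‑1,2‑diols, each giving the enal and the CH2CHO group of one arm, and leaves the 1,3‑diol, the esters and the alkene geometry untouched.

## Compound list

1 | (R)‑(−)‑carvone | CC1=CC[C@@H](C(C)=C)CC1=O | starting material
2 | (1R,4R,6R)‑1‑methyl‑4‑(prop‑1‑en‑2‑yl)‑7‑oxabicyclo[4.1.0]heptan‑2‑one | CC(=C)[C@@H]1C[C@H]2O[C@@]2(C)C(=O)C1 | intermediate
3 | (1R,6R)‑1‑methyl‑4‑(prop‑1‑en‑2‑yl)‑3‑(2,2,2‑trifluoroacetyl)‑7‑oxabicyclo[4.1.0]heptan‑2‑one, isopropenyl trans to the epoxide, C3 unassigned (enolised) | CC(=C)[C@@H]1C[C@H]2O[C@@]2(C)C(=O)C1C(=O)C(F)(F)F | intermediate (not isolated)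
4 | (1R,4S,6R)‑3‑diazo‑1‑methyl‑4‑(prop‑1‑en‑2‑yl)‑7‑oxabicyclo[4.1.0]heptan‑2‑one | CC(=C)[C@@H]1C[C@H]2O[C@@]2(C)C(=O)C1=[N+]=[N-] | intermediate
5 | methanol | CO | starting material
6 | [(1S,3S,5R)‑1‑methyl‑3‑(prop‑1‑en‑2‑yl)‑6‑oxabicyclo[3.1.0]hexan‑2‑ylidene]methanone (ketene) | CC(=C)[C@@H]1C[C@H]2O[C@@]2(C)C1=C=O | intermediate (not isolated)
7 | methoxy[(1S,3S,5R)‑1‑methyl‑3‑(prop‑1‑en‑2‑yl)‑6‑oxabicyclo[3.1.0]hexan‑2‑ylidene]methanol (ester enol) | CC(=C)[C@@H]1C[C@H]2O[C@@]2(C)C1=C(O)OC | intermediate (not isolated)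
8 | methyl (3R,5S)‑3‑hydroxy‑2‑methyl‑5‑(prop‑1‑en‑2‑yl)cyclopent‑1‑ene‑1‑carboxylate | COC(=O)C1=C(C)[C@H](O)C[C@H]1C(C)=C | intermediate
9 | methyl (3R,5S)‑3‑hydroxy‑5‑(3‑hydroxyprop‑1‑en‑2‑yl)‑2‑methylcyclopent‑1‑ene‑1‑carboxylate | COC(=O)C1=C(C)[C@H](O)C[C@H]1C(CO)=C | intermediate
10 | methyl (3R,5S)‑3‑[(9‑borabicyclo[3.3.1]nonan‑9‑yl)oxy]‑5‑{1‑(9‑borabicyclo[3.3.1]nonan‑9‑yl)‑3‑[(9‑borabicyclo[3.3.1]nonan‑9‑yl)oxy]propan‑2‑yl}‑2‑methylcyclopent‑1‑ene‑1‑carboxylate (both epimers at the side‑chain carbon) | COC(=O)C1=C(C)[C@H](OB2C3CCCC2CCC3)C[C@H]1C(COB2C3CCCC2CCC3)CB2C3CCCC2CCC3 | intermediate (not isolated)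
11 | methyl (3R,5S)‑5‑(1,3‑dihydroxypropan‑2‑yl)‑3‑hydroxy‑2‑methylcyclopent‑1‑ene‑1‑carboxylate | COC(=O)C1=C(C)[C@H](O)C[C@H]1C(CO)CO | intermediate
12 | methyl (3R,5S)‑5‑(2,2‑dimethyl‑1,3‑dioxan‑5‑yl)‑3‑hydroxy‑2‑methylcyclopent‑1‑ene‑1‑carboxylate | COC(=O)C1=C(C)[C@H](O)C[C@H]1C2COC(C)(C)OC2 | intermediate
13 | methyl (1R,2R,3R,5S)‑5‑(2,2‑dimethyl‑1,3‑dioxan‑5‑yl)‑3‑hydroxy‑2‑methylcyclopentane‑1‑carboxylate | COC(=O)[C@H]1[C@@H](C)[C@H](O)C[C@H]1C2COC(C)(C)OC2 | intermediate
14 | methyl (1S,2R,3R,5S)‑5‑(2,2‑dimethyl‑1,3‑dioxan‑5‑yl)‑3‑hydroxy‑2‑methylcyclopentane‑1‑carboxylate | COC(=O)[C@@H]1[C@@H](C)[C@H](O)C[C@H]1C2COC(C)(C)OC2 | intermediate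
15 | (1R,2R,3S,4R)‑4‑(2,2‑dimethyl‑1,3‑dioxan‑5‑yl)‑3‑(hydroxymethyl)‑2‑methylcyclopentan‑1‑ol | OC[C@@H]1[C@@H](C)[C@H](O)C[C@H]1C2COC(C)(C)OC2 | intermediate
16 | (3aR,6aR)‑2,2‑dimethyl‑3a,6a‑dihydro‑4H‑cyclopenta[d][1,3]dioxol‑4‑one | O=C1C=C[C@H]2OC(C)(C)O[C@@H]12 | starting material
17 | (3aR,6aR)‑2,2‑dimethyltetrahydro‑4H‑cyclopenta[d][1,3]dioxol‑4‑one | O=C1CC[C@H]2OC(C)(C)O[C@@H]12 | intermediate
18 | methyl bromoacetate | COC(=O)CBr | starting material
19 | lithium (3aR,6aR)‑2,2‑dimethyl‑6,6a‑dihydro‑3aH‑cyclopenta[d][1,3]dioxol‑4‑olate | [Li]OC1=CC[C@H]2OC(C)(C)O[C@@H]12 | intermediate (not isolated)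
20 | methyl 2‑[(3aR,5S,6aR)‑2,2‑dimethyl‑4‑oxotetrahydro‑4H‑cyclopenta[d][1,3]dioxol‑5‑yl]acetate | COC(=O)C[C@@H]1C[C@H]2OC(C)(C)O[C@H]2C1=O | intermediate
21 | ethyltriphenylphosphonium bromide | CC[P+](c1ccccc1)(c1ccccc1)c1ccccc1.[Br-] | starting material
22 | ethylidenetriphenylphosphorane | CC=P(c1ccccc1)(c1ccccc1)c1ccccc1 | intermediate (not isolated)
23 | methyl 2‑[(3aS,4E,5S,6aR)‑4‑ethylidene‑2,2‑dimethyltetrahydro‑4H‑cyclopenta[d][1,3]dioxol‑5‑yl]acetate | COC(=O)C[C@@H]1C[C@H]2OC(C)(C)O[C@H]2/C1=C/C | intermediate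
24 | 2‑[(3aS,4E,5S,6aR)‑4‑ethylidene‑2,2‑dimethyltetrahydro‑4H‑cyclopenta[d][1,3]dioxol‑5‑yl]acetic acid | OC(=O)C[C@@H]1C[C@H]2OC(C)(C)O[C@H]2/C1=C/C | intermediate
25 | [(1S,2R,3R,5R)‑5‑(2,2‑dimethyl‑1,3‑dioxan‑5‑yl)‑3‑({[(3aS,4E,5S,6aR)‑4‑ethylidene‑2,2‑dimethyltetrahydro‑4H‑cyclopenta[d][1,3]dioxol‑5‑yl]acetyl}oxy)‑2‑methylcyclopentyl]methyl [(3aS,4E,5S,6aR)‑4‑ethylidene‑2,2‑dimethyltetrahydro‑4H‑cyclopenta[d][1,3]dioxol‑5‑yl]acetate | O=C(C[C@@H]1C[C@H]2OC(C)(C)O[C@H]2/C1=C/C)OC[C@@H]3[C@@H](C)[C@H](OC(=O)C[C@@H]4C[C@H]5OC(C)(C)O[C@H]5/C4=C/C)C[C@H]3C6COC(C)(C)OC6 | intermediate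
26 | [(1S,2R,3R,5R)‑5‑(1,3‑dihydroxypropan‑2‑yl)‑3‑({[(1S,2E,3S,4R)‑2‑ethylidene‑3,4‑dihydroxycyclopentyl]acetyl}oxy)‑2‑methylcyclopentyl]methyl [(1S,2E,3S,4R)‑2‑ethylidene‑3,4‑dihydroxycyclopentyl]acetate | O=C(C[C@@H]1C[C@@H](O)[C@@H](O)/C1=C/C)OC[C@@H]2[C@@H](C)[C@H](OC(=O)C[C@@H]3C[C@@H](O)[C@@H](O)/C3=C/C)C[C@H]2C(CO)CO | intermediate
27 | [(1S,2R,3R,5R)‑5‑(1,3‑dihydroxypropan‑2‑yl)‑3‑{[(3S,4E)‑4‑formyl‑3‑(2‑oxoethyl)hex‑4‑enoyl]oxy}‑2‑methylcyclopentyl]methyl (3S,4E)‑4‑formyl‑3‑(2‑oxoethyl)hex‑4‑enoate | C/C=C(/C=O)[C@@H](CC=O)CC(=O)OC[C@@H]1[C@@H](C)[C@H](OC(=O)C[C@H](CC=O)/C(C=O)=C\C)C[C@H]1C(CO)CO | target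

## Step count and risks

Total step count: 16 (steps 1–9 for the ring, steps 10–13 for the arm acid, steps 14–16 shared). Longest linear sequence: 12 steps (1–9, then 14–16). The arm acid **24** is needed twice, so steps 10–13 are run on twice the molar scale.

**Step 3 (key step).** The most likely failure is that the carbene escapes rearrangement, by O–H insertion into methanol or by a 1,2‑hydride shift from the neighbouring ring CH, because the migrating carbon is fully substituted and carries oxygen, which lowers its migratory aptitude. A second possibility is ketonisation of the enol before the epoxide opens; this is cured by a catalytic amine and is not a change of route. The fallback forms the same ring bond by a Favorskii contraction and uses only known reaction types. It sets out from **2**. Opening with LiCl/CF3CO2H places chloride on the methyl‑bearing α‑carbon and gives (2S,3R,5R)‑2‑chloro‑3‑hydroxy‑2‑methyl‑5‑(prop‑1‑en‑2‑yl)cyclohexan‑1‑one F1. Treatment with t‑BuMe2SiOTf/Et3N and then N‑bromosuccinimide at −78 °C protects the hydroxyl and brominates the silyl enol ether, giving (2S,3R)‑6‑bromo‑3‑[(tert‑butyldimethylsilyl)oxy]‑2‑chloro‑2‑methyl‑5‑(prop‑1‑en‑2‑yl)cyclohexan‑1‑one F2. NaOMe in MeOH then brings about the Favorskii rearrangement of the α,α'‑dihalo ketone, in which loss of the second halide leaves the ring double bond, to give methyl (3R,5S)‑3‑[(tert‑butyldimethylsilyl)oxy]‑2‑methyl‑5‑(prop‑1‑en‑2‑yl)cyclopent‑1‑ene‑1‑carboxylate F3. HF·pyridine returns the route to **8**.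

**Step 7.** The hydrogenation may stall, because the alkene is tetrasubstituted and conjugated to the ester and the iridium catalyst deactivates quickly with slow substrates. The fallback moves the hydrogenation to a more reactive alkene and sets C1 afterwards. It sets out from **12**. Reduction with i‑Bu2AlH gives (1R,4S)‑4‑(2,2‑dimethyl‑1,3‑dioxan‑5‑yl)‑3‑(hydroxymethyl)‑2‑methylcyclopent‑2‑en‑1‑ol F4. Its non‑conjugated tetrasubstituted alkene is hydrogenated with [Ir(cod)(PCy3)(py)]PF6 from the face of the ring hydroxyl to give (1R,2R,3R,4R)‑4‑(2,2‑dimethyl‑1,3‑dioxan‑5‑yl)‑3‑(hydroxymethyl)‑2‑methylcyclopentan‑1‑ol F5. TEMPO/PhI(OAc)2 oxidises only the primary alcohol to (1R,2R,3R,5S)‑5‑(2,2‑dimethyl‑1,3‑dioxan‑5‑yl)‑3‑hydroxy‑2‑methylcyclopentane‑1‑carbaldehyde F6. K2CO3 in MeOH epimerises the formyl group to the all‑trans arrangement, and NaBH4 in the same flask gives **15**.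

**Step 12.** Two things may go wrong: poor E/Z selectivity, because an α‑oxygen can draw the ylide's methyl group to its own side and work against the steric preference, and partial epimerisation of the α‑centre by the basic ylide. The fallback replaces the Wittig reaction by a Peterson olefination, which is stereoconvergent. It sets out from **20**. Addition of Me3SiCH(CH3)MgCl premixed with CeCl3 (THF, −78 °C, non‑basic, ketone‑selective) gives methyl 2‑[(3aR,5S,6aR)‑4‑hydroxy‑2,2‑dimethyl‑4‑[1‑(trimethylsilyl)ethyl]tetrahydro‑4H‑cyclopenta[d][1,3]dioxol‑5‑yl]acetate F7 as two diastereomers at the silyl‑bearing carbon. They are separated; one is eliminated syn with KN(SiMe3)2 and the other anti with BF3·OEt2, and both give **23**.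

**Step 4.** The oxidation may run on to the enal, may oxidise the secondary allylic alcohol, or may give low conversion, as is common for isopropenyl groups. The fallback uses an ene‑type chlorination in place of the selenium reagent. It sets out from **8**. Ca(OCl)2 with solid CO2 in CH2Cl2/H2O gives methyl (3R,5R)‑5‑(3‑chloroprop‑1‑en‑2‑yl)‑3‑hydroxy‑2‑methylcyclopent‑1‑ene‑1‑carboxylate F8. NaOAc in DMF gives methyl (3R,5S)‑5‑[3‑(acetyloxy)prop‑1‑en‑2‑yl]‑3‑hydroxy‑2‑methylcyclopent‑1‑ene‑1‑carboxylate F9, and K2CO3 in MeOH gives **9**.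

**Step 2.** The lithium enolate of the epoxy ketone may self‑condense or be acylated on oxygen, so that trifluoroacetylation is incomplete. The fallback avoids strong base. It sets out from **2**. Heating with tert‑butoxybis(dimethylamino)methane gives (1R,4S,6R)‑3‑[(dimethylamino)methylidene]‑1‑methyl‑4‑(prop‑1‑en‑2‑yl)‑7‑oxabicyclo[4.1.0]heptan‑2‑one F10, and diazo transfer to this enaminone with MsN3 gives **4**.

## Further compounds

F1 | step 3 | (2S,3R,5R)‑2‑chloro‑3‑hydroxy‑2‑methyl‑5‑(prop‑1‑en‑2‑yl)cyclohexan‑1‑one | C1C(=O)[C@@](C)(Cl)[C@H](O)C[C@H]1C(C)=C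
F2 | step 3 | (2S,3R)‑6‑bromo‑3‑[(tert‑butyldimethylsilyl)oxy]‑2‑chloro‑2‑methyl‑5‑(prop‑1‑en‑2‑yl)cyclohexan‑1‑one (isopropenyl trans to the silyloxy group, either configuration at C6) | BrC1C(=O)[C@@](C)(Cl)[C@H](O[Si](C)(C)C(C)(C)C)C[C@H]1C(C)=C
F3 | step 3 | methyl (3R,5S)‑3‑[(tert‑butyldimethylsilyl)oxy]‑2‑methyl‑5‑(prop‑1‑en‑2‑yl)cyclopent‑1‑ene‑1‑carboxylate | COC(=O)C1=C(C)[C@H](O[Si](C)(C)C(C)(C)C)C[C@H]1C(C)=C
F4 | step 7 | (1R,4S)‑4‑(2,2‑dimethyl‑1,3‑dioxan‑5‑yl)‑3‑(hydroxymethyl)‑2‑methylcyclopent‑2‑en‑1‑ol | OCC1=C(C)[C@H](O)C[C@H]1C2COC(C)(C)OC2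
F5 | step 7 | (1R,2R,3R,4R)‑4‑(2,2‑dimethyl‑1,3‑dioxan‑5‑yl)‑3‑(hydroxymethyl)‑2‑methylcyclopentan‑1‑ol | OC[C@H]1[C@@H](C)[C@H](O)C[C@H]1C2COC(C)(C)OC2
F6 | step 7 | (1R,2R,3R,5S)‑5‑(2,2‑dimethyl‑1,3‑dioxan‑5‑yl)‑3‑hydroxy‑2‑methylcyclopentane‑1‑carbaldehyde | O=C[C@H]1[C@@H](C)[C@H](O)C[C@H]1C2COC(C)(C)OC2
F7 | step 12 | methyl 2‑[(3aR,5S,6aR)‑4‑hydroxy‑2,2‑dimethyl‑4‑[1‑(trimethylsilyl)ethyl]tetrahydro‑4H‑cyclopenta[d][1,3]dioxol‑5‑yl]acetate (diastereomers at C4 and at the silyl‑bearing carbon) | COC(=O)C[C@@H]1C[C@H]2OC(C)(C)O[C@H]2C1(O)C(C)[Si](C)(C)C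
F8 | step 4 | methyl (3R,5R)‑5‑(3‑chloroprop‑1‑en‑2‑yl)‑3‑hydroxy‑2‑methylcyclopent‑1‑ene‑1‑carboxylate | COC(=O)C1=C(C)[C@H](O)C[C@H]1C(CCl)=C
F9 | step 4 | methyl (3R,5S)‑5‑[3‑(acetyloxy)prop‑1‑en‑2‑yl]‑3‑hydroxy‑2‑methylcyclopent‑1‑ene‑1‑carboxylate | COC(=O)C1=C(C)[C@H](O)C[C@H]1C(COC(C)=O)=C
F10 | step 2 | (1R,4S,6R)‑3‑[(dimethylamino)methylidene]‑1‑methyl‑4‑(prop‑1‑en‑2‑yl)‑7‑oxabicyclo[4.1.0]heptan‑2‑one | CC(=C)[C@@H]1C[C@H]2O[C@@]2(C)C(=O)C1=CN(C)C
A1 | alternative 1 | [(1S,2R,3R,5R)‑5‑(2,2‑di‑tert‑butyl‑1,3,2‑dioxasilinan‑5‑yl)‑2‑methyl‑3‑{[5‑oxo‑3‑(2‑oxoethyl)pentanoyl]oxy}cyclopentyl]methyl 5‑oxo‑3‑(2‑oxoethyl)pentanoate | O=CCC(CC=O)CC(=O)OC[C@@H]1[C@@H](C)[C@H](OC(=O)CC(CC=O)CC=O)C[C@H]1C1CO[Si](C(C)(C)C)(C(C)(C)C)OC1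
A2 | alternative 1 | [(1S,2R,3R,5R)‑5‑(2,2‑di‑tert‑butyl‑1,3,2‑dioxasilinan‑5‑yl)‑3‑{[(3S,4E)‑4‑formyl‑3‑(2‑oxoethyl)hex‑4‑enoyl]oxy}‑2‑methylcyclopentyl]methyl (3S,4E)‑4‑formyl‑3‑(2‑oxoethyl)hex‑4‑enoate | C/C=C(/C=O)[C@@H](CC=O)CC(=O)OC[C@@H]1[C@@H](C)[C@H](OC(=O)C[C@H](CC=O)/C(C=O)=C\C)C[C@H]1C1CO[Si](C(C)(C)C)(C(C)(C)C)OC1
A3 | alternative 2 | (3R,4S)‑1‑diazo‑5‑(2,2‑dimethyl‑1,3‑dioxan‑5‑ylidene)‑3‑methyl‑4‑[(pivaloyloxy)methyl]pentan‑2‑one | CC(C)(C)C(=O)OC[C@H]([C@@H](C)C(=O)C=[N+]=[N-])C=C1COC(C)(C)OC1
A4 | alternative 2 | 2',2'‑dimethyl‑3‑methyl‑4‑(pivaloyloxymethyl)spiro[bicyclo[3.1.0]hexane‑6,5'‑[1,3]dioxan]‑2‑one (methyl and pivaloyloxymethyl trans) | CC(C)(C)C(=O)OC[C@@H]1[C@@H](C)C(=O)[C@@H]2[C@H]1C23COC(C)(C)OC3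
A5 | alternative 3 | (R)‑4‑(2,2‑dimethyl‑1,3‑dioxan‑5‑yl)cyclopent‑2‑en‑1‑one | O=C1C=C[C@H](C2COC(C)(C)OC2)C1
A6 | alternative 3 | (2R,3S,4R)‑4‑(2,2‑dimethyl‑1,3‑dioxan‑5‑yl)‑3‑ethenyl‑2‑methylcyclopentan‑1‑one (all‑trans) | C=C[C@@H]1[C@@H](C)C(=O)C[C@H]1C2COC(C)(C)OC2
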